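(The numbers in the tables come from a simulation for an exercise, and the scatter is random.)

The target and its isomer together hold the substrate that the coupling partner has caught, so we want to know where the catching stops.

| setting | dusk | north-east | north | south-west |
|---|---|---|---|---|
| substrate | 0.050 M | 0.050 M | 0.050 M | 0.050 M |
| coupling partner | 5 equiv | 2.50 equiv | 2.50 equiv | 2.50 equiv |
| temperature | 60 °C | 80 °C | 60 °C | 70 °C |
| remark | run made earlier |  |  |  |
| time |  | 20 min | 20 min | 20 min |

dusk run (percent of the substrate charged)

| time / s | target / % | substrate / % | isomer of the product / % |
|---|---|---|---|
| 15.0 | 8.1 | 91.3 | 0.5 |
| 40.0 | 18.9 | 81.1 | 1.4 |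
| 80.0 | 27.8 | 69.2 | 3.3 |
| 120 | 34.0 | 61.2 | 4.4 |

(readings scatter by 1 percentage point)

- the analysis behind the earlier runs scatters by 1 percentage point, standard deviation
- on the list of suspects stand: substrate + coupling partner <-> target; 2 coupling partner -> self-condensation product; target <-> isomer of the product
- the earlier runs do not show what temperature does; that part of a forecast is a guess

* which of these there is most of at the end, counted by the substrate in it, north-east (target / substrate / isomer of the product)
* which of these there is most of at the end, counted by the substrate in it, north (target / substrate / isomer of the product)
* which of these there is most of at the end, counted by the substrate in it, south-west (target / substrate / isomer of the product)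
* how much there is at the end of the one of these that leads, in percent of the substrate charged: north-east
* how much there is at the end of the one of these that leads, in percent of the substrate charged: north
* how much there is at the end of the one of these that leads, in percent of the substrate charged: south-west

In the dusk run the logarithmic decay constant of the substrate falls from 0.006068 s⁻¹ over the first reading to 0.003071 s⁻¹ between the last two. A way back could do this, and so could partner lost to itself; the dusk run has no partner reading to part them, and we commit to the loss. Then the reciprocal of that constant climbs steadily in time, with a slope equal to the selectivity factor plus substrate over partner. Taking that last ratio as charged, we read 1.54, the partner selectivity factor: how much faster partner goes to self-condensation than to substrate, at equal amounts. The scatter makes this a rough reading.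

Now the ladder for north, at 2.50 equiv. Partner loses itself on a time of 5.49 min divided by the factor, 3.57 min, which is shorter than the 5.49 min in which it catches substrate. At that first rung we reckon substrate near 63.7%. Target turns to isomer on 9.73 min, read from isomer over accumulated target. The asked 20 min is twice that, so we expect isomer ahead of target. Counting partner against substrate, with no way back, gives our reckoned stop, the substrate left once partner is gone: 20.5%. North at 20 min should still hold about 29.3%, above the stop. Warmth is our guess: we hold the factor fixed, so warmer flasks should lie closer to the stop.

The forecast, whose picture differs from ours in that “Substrate and target equilibrate quickly”, names isomer of the product as leader with 44% in north, 62% in south-west and 75% in north-east.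

North gives isomer of the product at 50.9%, south-west isomer of the product at 67.1%, north-east isomer of the product at 70.9%.

    substrate + coupling partner ⇌ target (K = 285 L mol⁻¹, k = 0.0234 L mol⁻¹ s⁻¹, Ea = 56.0 kJ mol⁻¹, ΔH = −34.0 kJ mol⁻¹)
    2 coupling partner → self-condensation product (k = 0.0133 L mol⁻¹ s⁻¹, Ea = 56.0 kJ mol⁻¹)
    target ⇌ isomer of the product (K = 20.8, k = 0.00193 s⁻¹, Ea = 90.0 kJ mol⁻¹, ΔH = −33.0 kJ mol⁻¹)
    (constants at 60 °C)

At the start of north-east, self-condensation uses partner 2.8 times as fast as the forward coupling step. North at 20.0 min holds 33.0% substrate with 13.8% of its partner left, above the reckoned stop of 20.5%, but at 200 min it holds 15.8%, below that stop. A flask like north-east with 0.620 equiv has a reckoned stop of 58.6%, and at 20.0 min it holds 58% substrate with 4.1% of its partner left.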